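**Retrosynthetic overview**

1. Feature: in the cis-fused tetrahydrobenzofuran-2,5-dione core, the lactone oxygen O1 on C7a and the ketone oxygen on C5 lie 1,4 to each other across the C6=C7 alkene of the carbocycle. This is the pattern left by adding two oxygen nucleophiles to the ends of a C7a=C7–C6=C5 diene.
2. Key disconnection (C7a–O1 and C5–O, γ-lactone formed last): palladium-catalysed 1,4-acetoxylactonisation of diene acid 18. The quaternary carbon C3a alone fixes C7a through the obligatory cis fusion; the C5 acetate is then cleaved and oxidised to the ketone.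
3. Diene acid 18 comes from the 4,4-disubstituted cyclohex-2-enone 12 by enol triflation at its only enolisable carbon and formate reduction. The acetic acid arm is carried as a silyloxyethyl group and oxidised at the end.
4. Enone 12 comes from the valinol-derived bicyclic lactam 3: two enolate alkylations (iodide 4, then farnesyl bromide 7) set the quaternary carbon, and hydride reduction, hydrolysis and aldol condensation close the six-membered ring.
5. Ring order: carbocycle (step 4), then γ-lactone (step 10).

Key step: step 10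

**Assumptions and conventions**

- Stereochemical assumption: the second alkylation of the valinol-derived bicyclic lactam enolate is taken to occur on the face anti to the angular C8a methyl group, the usual course for this lactam class. All configurations below follow from it.
- Choice of stereocontrol: the quaternary carbon carries two CH2R groups of similar size, which gives a catalytic enamine annulation no handle for facial control, so an auxiliary-controlled alkylation is used. The acid arm is masked as a silyl ether because the lactam is later reduced with hydride.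
- Farnesyl = (2E,6E)-3,7,11-trimethyldodeca-2,6,10-trien-1-yl; TBDPS = tert-butyldiphenylsilyl. (R)-Valinol 1, acid 2, iodide 4 and bromide 7 are taken as catalogue compounds.

**Route**

Step 1
Reactants: 1 (R)-valinol; 2 5-oxohexanoic acid
Product: 3 (3R,8aS)-3-isopropyl-8a-methyl-2,3,6,7,8,8a-hexahydro-5H-oxazolo[3,2-a]pyridin-5-one
Conditions: toluene, reflux, Dean–Stark
Reagents that add atoms: none
Why: Meyers bicyclic lactam synthesis: amide formation and intramolecular N,O-ketalisation under azeotropic water removal are reversible at the ketal carbon, so the valinol centre should set C8a under thermodynamic control with the angular methyl cis to isopropyl.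

Step 2
Reactants: 3 bicyclic lactam; 4 tert-butyl(2-iodoethoxy)diphenylsilane
Product: 6 (3R,8aS)-6-[2-(TBDPS-oxy)ethyl] lactam (C6 epimers), via lithium enolate 5 (not isolated)
Conditions: LiN(iPr)2, THF, −78 °C; then 4, DMPU, −78 → −20 °C
Reagents that add atoms: none
Why: Amide enolate alkylation: the lithium lactam enolate displaces iodide from the primary iodide, and the C6 configuration formed here is irrelevant because C6 is re-enolised in step 3.

Step 3
Reactants: 6 mono-alkylated lactam; 7 (2E,6E)-farnesyl bromide
Product: 9 (3R,6S,8aS)-6-farnesyl-6-[2-(TBDPS-oxy)ethyl] lactam, via lithium enolate 8 (not isolated)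
Conditions: LiN(iPr)2, THF, −78 °C; then 7, −78 °C; chromatography to remove any C6 epimer
Reagents that add atoms: none
Why: Meyers second alkylation: the tetrasubstituted lactam enolate attacks the primary allylic bromide by SN2 (chain geometry untouched) on the face anti to the angular C8a methyl, which places farnesyl trans to that methyl and sets the quaternary carbon (future C3a) as 6S.

Step 4
Reactants: 9 dialkylated lactam
Product: 12 (S)-4-farnesyl-4-[2-(TBDPS-oxy)ethyl]cyclohex-2-en-1-one, via carbinolamine 10 (not isolated), via keto aldehyde 11 (not isolated)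
Conditions: NaAlH2(OCH2CH2OMe)2 (Red-Al), toluene, −20 → 0 °C; then Bu4NH2PO4 (1 M aq), EtOH, reflux
Reagents that add atoms: water, O
Why: Meyers unmasking sequence: hydride reduces the lactam only to the carbinolamine, buffered hydrolysis releases valinol and the 5-oxo aldehyde, and intramolecular aldol condensation through the methyl ketone CH3 (the only enolisable site that reaches the non-enolisable aldehyde in a six-membered closure) gives the cyclohexenone without touching the quaternary centre.

Step 5
Reactants: 12 enone
Product: 14 (R)-4-farnesyl-4-[2-(TBDPS-oxy)ethyl]cyclohexa-1,5-dien-1-yl trifluoromethanesulfonate, via lithium dienolate 13 (not isolated)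
Conditions: LiN(iPr)2, THF, −78 °C; then PhNTf2, −78 → 0 °C
Reagents that add atoms: N-phenylbis(trifluoromethanesulfonimide) (PhNTf2), O=S(=O)(N(c1ccccc1)S(=O)(=O)C(F)(F)F)C(F)(F)F
Why: Enol triflate formation: C6 carries the only enolisable protons of the enone (C4 is quaternary), so deprotonation gives a single cross-conjugated dienolate, which PhNTf2 sulfonylates on oxygen.

Step 6
Reactants: 14 dienyl triflate
Product: 15 tert-butyl{2-[(1S)-1-farnesylcyclohexa-2,4-dien-1-yl]ethoxy}diphenylsilane
Conditions: Pd(OAc)2 (5 mol%), PPh3 (10 mol%), Bu3N, HCO2H, DMF, 60 °C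
Reagents that add atoms: none
Why: Palladium-catalysed formate reduction of an enol triflate: oxidative addition of zerovalent palladium to the C–OTf bond, exchange of triflate for formate, loss of CO2 and C–H reductive elimination replace OTf by H with both double bonds left in place.

Step 7
Reactants: 15 silyl ether
Product: 16 2-[(1S)-1-farnesylcyclohexa-2,4-dien-1-yl]ethan-1-ol
Conditions: Bu4NF, THF, 20 °C
Reagents that add atoms: none
Why: Fluoride-induced silyl ether cleavage, driven by the strong Si–F bond; no other group in 15 reacts with fluoride.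

Step 8
Reactants: 16 alcohol
Product: 17 2-[(1S)-1-farnesylcyclohexa-2,4-dien-1-yl]acetaldehyde
Conditions: Dess–Martin periodinane, CH2Cl2, 0 → 20 °C
Reagents that add atoms: none
Why: Dess–Martin oxidation of the primary alcohol stops at the aldehyde under near-neutral conditions that leave the diene and the trisubstituted alkenes untouched.

Step 9
Reactants: 17 aldehyde
Product: 18 2-[(1S)-1-farnesylcyclohexa-2,4-dien-1-yl]acetic acid
Conditions: NaClO2, NaH2PO4, 2-methyl-2-butene (large excess), t-BuOH/H2O, 0 → 20 °C
Reagents that add atoms: sodium chlorite, [Na+].[O-]Cl=O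
Why: Pinnick oxidation: chlorous acid converts the aldehyde into the acid, and the excess 2-methyl-2-butene consumes the hypochlorous acid formed before it can attack the diene or the farnesyl alkenes.

Step 10
Reactants: 18 diene acid
Product: 19 (3aR,5S,7aR)-5-acetoxy-3a-farnesyl-3a,4,5,7a-tetrahydro-1-benzofuran-2(3H)-one
Conditions: Pd(OAc)2 (5 mol%), p-benzoquinone (2 equiv), LiOAc (2 equiv), acetone/AcOH 4:1, 20 °C, chloride-free
Reagents that add atoms: acetic acid (delivered as acetate from LiOAc/AcOH), CC(=O)O
Why: Divalent palladium binds the conjugated diene (the isolated trisubstituted farnesyl alkenes are much weaker ligands), and the tethered carboxylate adds to the nearer diene terminus C7a on the face opposite palladium, a 5-exo closure that forms the γ-lactone and an η3-allyl palladium unit over C7–C6–C5. Benzoquinone coordinates to this allyl complex and induces transfer of acetate from palladium to the remote terminus C5, releasing zerovalent palladium, which benzoquinone reoxidises. The closest known reaction is the palladium diacetate/benzoquinone 1,4-acetoxylactonisation of cyclohexa-2,4-dienylacetic acids, of which 18 is a member with a fully substituted ring carbon. C7a is controlled by C3a, because a γ-lactone on a six-membered ring can only be cis-fused and the acid arm is fixed on C3a; C5 is controlled by the palladium face, so under chloride-free conditions acetate should arrive syn to the metal and end trans to O1. The step needs chemoselectivity for the diene (secured by η4 binding) and 1,4- over 1,2-regioselectivity (attack at C5, away from the congested C7a–C3a junction); the C5 configuration is of no consequence, since C5 becomes the ketone carbon.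

Step 11
Reactants: 19 acetoxy lactone
Product: 20 (3aR,5S,7aR)-3a-farnesyl-5-hydroxy-3a,4,5,7a-tetrahydro-1-benzofuran-2(3H)-one
Conditions: K2CO3 (0.2 equiv), MeOH, 0 °C; pH 5 buffer work-up
Reagents that add atoms: none
Why: Base-catalysed transesterification: methoxide cleaves the unhindered secondary acetate faster than it opens the lactone, whose carbonyl sits next to a neopentyl-type methylene and which re-closes in any case because the cis-fused γ-lactone is the favoured form.

Step 12
Reactants: 20 allylic alcohol
Product: 21 (3aR,7aR)-3a-farnesyl-3a,7a-dihydro-1-benzofuran-2,5(3H,4H)-dione (CNP0400313.1)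
Conditions: MnO2 (activated, excess), CH2Cl2, 20 °C
Reagents that add atoms: none
Why: Manganese dioxide oxidises allylic alcohols selectively, so the C5 carbinol becomes the enone carbonyl while the lactone, C7a and the isolated alkenes stay untouched under neutral conditions.

**Compound list**

1 | (R)-valinol, (2R)-2-amino-3-methylbutan-1-ol | CC(C)[C@@H](N)CO | starting material
2 | 5-oxohexanoic acid | CC(=O)CCCC(=O)O | starting material
3 | (3R,8aS)-3-isopropyl-8a-methyl-2,3,6,7,8,8a-hexahydro-5H-oxazolo[3,2-a]pyridin-5-one | CC(C)[C@@H]1CO[C@@]2(C)CCCC(=O)N12 | intermediate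
4 | tert-butyl(2-iodoethoxy)diphenylsilane | CC(C)(C)[Si](OCCI)(c1ccccc1)c1ccccc1 | starting material
5 | lithium enolate of 3 | CC(C)[C@@H]1CO[C@@]2(C)CCC=C(O[Li])N12 | intermediate (not isolated)
6 | (3R,8aS)-6-[2-(TBDPS-oxy)ethyl]-3-isopropyl-8a-methyl lactam, C6 epimers | CC(C)[C@@H]1CO[C@@]2(C)CCC(CCO[Si](c3ccccc3)(c3ccccc3)C(C)(C)C)C(=O)N12 | intermediate
7 | (2E,6E)-farnesyl bromide | CC(C)=CCC/C(C)=C/CC/C(C)=C/CBr | starting material
8 | lithium enolate of 6 | CC(C)[C@@H]1CO[C@@]2(C)CCC(CCO[Si](c3ccccc3)(c3ccccc3)C(C)(C)C)=C(O[Li])N12 | intermediate (not isolated)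
9 | (3R,6S,8aS)-6-farnesyl-6-[2-(TBDPS-oxy)ethyl]-3-isopropyl-8a-methyl lactam (farnesyl trans to the angular methyl) | CC(C)=CCC/C(C)=C/CC/C(C)=C/C[C@]1(CCO[Si](c2ccccc2)(c2ccccc2)C(C)(C)C)CC[C@]2(C)OC[C@@H](C(C)C)N2C1=O | intermediate
10 | carbinolamine from 9 (5-hydroxy, C5 epimers; 3R,6S,8aS) | CC(C)=CCC/C(C)=C/CC/C(C)=C/C[C@]1(CCO[Si](c2ccccc2)(c2ccccc2)C(C)(C)C)CC[C@]2(C)OC[C@@H](C(C)C)N2C1O | intermediate (not isolated)
11 | (2S)-2-farnesyl-5-oxo-2-[2-(TBDPS-oxy)ethyl]hexanal | CC(C)=CCC/C(C)=C/CC/C(C)=C/C[C@](C=O)(CCO[Si](c1ccccc1)(c1ccccc1)C(C)(C)C)CCC(C)=O | intermediate (not isolated)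
12 | (S)-4-farnesyl-4-[2-(TBDPS-oxy)ethyl]cyclohex-2-en-1-one | CC(C)=CCC/C(C)=C/CC/C(C)=C/C[C@]1(CCO[Si](c2ccccc2)(c2ccccc2)C(C)(C)C)CCC(=O)C=C1 | intermediate
13 | lithium dienolate of 12 | CC(C)=CCC/C(C)=C/CC/C(C)=C/C[C@]1(CCO[Si](c2ccccc2)(c2ccccc2)C(C)(C)C)CC=C(O[Li])C=C1 | intermediate (not isolated)
14 | (R)-4-farnesyl-4-[2-(TBDPS-oxy)ethyl]cyclohexa-1,5-dien-1-yl trifluoromethanesulfonate | CC(C)=CCC/C(C)=C/CC/C(C)=C/C[C@]1(CCO[Si](c2ccccc2)(c2ccccc2)C(C)(C)C)CC=C(OS(=O)(=O)C(F)(F)F)C=C1 | intermediate
15 | tert-butyl{2-[(1S)-1-farnesylcyclohexa-2,4-dien-1-yl]ethoxy}diphenylsilane | CC(C)=CCC/C(C)=C/CC/C(C)=C/C[C@]1(CCO[Si](c2ccccc2)(c2ccccc2)C(C)(C)C)CC=CC=C1 | intermediate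
16 | 2-[(1S)-1-farnesylcyclohexa-2,4-dien-1-yl]ethan-1-ol | CC(C)=CCC/C(C)=C/CC/C(C)=C/C[C@]1(CCO)CC=CC=C1 | intermediate
17 | 2-[(1S)-1-farnesylcyclohexa-2,4-dien-1-yl]acetaldehyde | CC(C)=CCC/C(C)=C/CC/C(C)=C/C[C@]1(CC=O)CC=CC=C1 | intermediate
18 | 2-[(1S)-1-farnesylcyclohexa-2,4-dien-1-yl]acetic acid | CC(C)=CCC/C(C)=C/CC/C(C)=C/C[C@]1(CC(=O)O)CC=CC=C1 | intermediate (key-step precursor)
19 | (3aR,5S,7aR)-5-acetoxy-3a-farnesyl-3a,4,5,7a-tetrahydro-1-benzofuran-2(3H)-one (cis-fused; acetate trans to O1) | CC(C)=CCC/C(C)=C/CC/C(C)=C/C[C@]12C[C@H](OC(C)=O)C=C[C@H]1OC(=O)C2 | intermediate (key-step product)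
20 | (3aR,5S,7aR)-3a-farnesyl-5-hydroxy-3a,4,5,7a-tetrahydro-1-benzofuran-2(3H)-one | CC(C)=CCC/C(C)=C/CC/C(C)=C/C[C@]12C[C@H](O)C=C[C@H]1OC(=O)C2 | intermediate
21 | (3aR,7aR)-3a-farnesyl-3a,7a-dihydro-1-benzofuran-2,5(3H,4H)-dione | CC(C)=CCC/C(C)=C/CC/C(C)=C/C[C@]12CC(=O)C=C[C@H]1OC(=O)C2 | target

**Totals**

Total step count: 12. Longest linear sequence: 12 steps (from 1 and 2 to 21).

**Steps most likely to fail**

1. Step 10 (key step). What may go wrong:
   - [4+2] cycloaddition of the diene with benzoquinone;
   - palladium-mediated allylic oxidation of the farnesyl chain;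
   - 1,2- instead of 1,4-addition;
   - loss of enantiopurity through palladium hydride-induced migration of the diene before cyclisation.

   Fallback, from 18 back to the route at 20: phenylselenolactonisation of 18 with N-(phenylseleno)phthalimide and catalytic camphorsulfonic acid in CH2Cl2 at 0 °C closes the same cis γ-lactone by anti 1,2-addition across C7a=C7. This should give the allylic selenide 3a-farnesyl-7-(phenylseleno)-3a,4,7,7a-tetrahydro-1-benzofuran-2(3H)-one F1 (selenium trans to O1, alkene at C5=C6). Oxidation with NaIO4 (NaHCO3, MeOH/H2O, 0 °C) gives the selenoxide F2. A suprafacial [2,3]-sigmatropic shift carries oxygen to C5 on the face that selenium occupied and moves the alkene to C6=C7, giving the C5 selenenate F3. Cleavage of its Se–O bond on aqueous work-up gives 20, which goes on through step 12.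

2. Step 3. What may go wrong: poor facial discrimination in the alkylation of the tetrasubstituted enolate 8, for instance if the silyloxyethyl group already on the enolate shields or chelates on the endo face. Any unseparated C6 epimer leads to the enantiomeric series and erodes enantiopurity.

   Fallback, from 2 back to the route at 12: the order of the two alkylations is reversed on the enantiomeric template. (S)-Valinol and 2 (toluene, reflux, Dean–Stark) give the (3S,8aR) lactam F4. Deprotonation with LiN(iPr)2 gives its lithium enolate F5, and 7 gives the 6-farnesyl lactam F6. A second deprotonation gives the lithium enolate F7, and alkylation with the unbranched iodide 4 (THF/DMPU), now entering anti to the angular methyl, gives the (3S,6S,8aR) dialkylated lactam F8. Reduction with NaAlH2(OCH2CH2OMe)2 gives the carbinolamine F9, whose buffered hydrolysis gives the same keto aldehyde 11 and hence 12.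

3. Step 6. What may go wrong: migration of the diene by palladium hydride addition and re-elimination (hydride adding at one diene terminus and leaving from the ring CH2). This would move the diene to the other side of the quaternary carbon and so racemise 15, because the two enantiomers differ only in the side on which the diene lies. Partial reduction of the diene is a second possibility.

   Fallback, from 12 back to the route at 15, palladium-free (Shapiro reaction): condensation of 12 with TsNHNH2 (MeOH, 20 °C) gives the tosylhydrazone F10. LiN(iPr)2 (3 equiv, THF, −78 → 20 °C) removes N–H and a C6 proton, and loss of sulfinate and dinitrogen gives the dienyllithium F11. Protonation with water gives 15 without passing through triflate 14.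

**Further compounds**

F1 | step 10 | 3a-farnesyl-7-(phenylseleno)-3a,4,7,7a-tetrahydro-1-benzofuran-2(3H)-one (cis-fused, Se trans to O1) | CC(C)=CCC/C(C)=C/CC/C(C)=C/C[C@]12CC=C[C@H]([Se]c3ccccc3)[C@H]1OC(=O)C2
F2 | step 10 | selenoxide of F1 | CC(C)=CCC/C(C)=C/CC/C(C)=C/C[C@]12CC=C[C@H]([Se](=O)c3ccccc3)[C@H]1OC(=O)C2
F3 | step 10 | C5 benzeneselenenate of 20 | CC(C)=CCC/C(C)=C/CC/C(C)=C/C[C@]12C[C@H](O[Se]c3ccccc3)C=C[C@H]1OC(=O)C2
F4 | step 3 | (3S,8aR)-3-isopropyl-8a-methyl-2,3,6,7,8,8a-hexahydro-5H-oxazolo[3,2-a]pyridin-5-one | CC(C)[C@H]1CO[C@]2(C)CCCC(=O)N12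
F5 | step 3 | lithium enolate of F4 | CC(C)[C@H]1CO[C@]2(C)CCC=C(O[Li])N12
F6 | step 3 | (3S,8aR)-6-farnesyl lactam, C6 epimers | CC(C)=CCC/C(C)=C/CC/C(C)=C/CC1CC[C@@]2(C)OC[C@H](C(C)C)N2C1=O
F7 | step 3 | lithium enolate of F6 | CC(C)=CCC/C(C)=C/CC/C(C)=C/CC=1CC[C@@]2(C)OC[C@H](C(C)C)N2C=1O[Li]
F8 | step 3 | (3S,6S,8aR)-6-farnesyl-6-[2-(TBDPS-oxy)ethyl] lactam (farnesyl cis to the angular methyl) | CC(C)=CCC/C(C)=C/CC/C(C)=C/C[C@]1(CCO[Si](c2ccccc2)(c2ccccc2)C(C)(C)C)CC[C@@]2(C)OC[C@H](C(C)C)N2C1=O
F9 | step 3 | carbinolamine from F8 (C5 epimers) | CC(C)=CCC/C(C)=C/CC/C(C)=C/C[C@]1(CCO[Si](c2ccccc2)(c2ccccc2)C(C)(C)C)CC[C@@]2(C)OC[C@H](C(C)C)N2C1O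
F10 | step 6 | tosylhydrazone of 12 | CC(C)=CCC/C(C)=C/CC/C(C)=C/C[C@]1(CCO[Si](c2ccccc2)(c2ccccc2)C(C)(C)C)CCC(=NNS(=O)(=O)c2ccc(C)cc2)C=C1
F11 | step 6 | dienyllithium from F10 (lithium at the former carbonyl carbon) | CC(C)=CCC/C(C)=C/CC/C(C)=C/C[C@]1(CCO[Si](c2ccccc2)(c2ccccc2)C(C)(C)C)CC=C([Li])C=C1
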